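**Retrosynthetic overview**

1. Target 29 ⇒ hydroxylactam 26 by cutting the spiro C3–O bond to the peri oxygen on C8' (last ring, closed enantioselectively with a chiral phosphoric acid); 26 ⇒ keto ester 21 + O-silylated ethanolamine 22 (lactam ring).
2. The strategy rests on ring A (the benzene ring of the isoindolinone): C4 (OCH3), C3a (bond to spiro C3) and C7a (bond to the lactam C1=O) are three contiguous carbons. This is the pattern left when 3-methoxy-2-pyrone 2 adds to an alkyne with a ketone on one carbon and an ester on the other and CO2 is lost: 21 ⇒ 2 + ynone 19.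
3. 19 ⇒ naphthaldehyde 15 + methyl propiolate 16 (acetylide addition, oxidation); 15 ⇒ aryl bromide 12 (Br–Li exchange, DMF).
4. 12 ⇒ naphthoate 7, built by Stobbe condensation of 3 with 4 and ring closure; bromine is placed on C5 of 7 while the ester and acetate deactivate the other ring, then CO2Et → CH3.
5. Ring order: second naphthalene ring → ring A (cycloaddition) → lactam ring → naphtho[1,8-bc]furan ring.

Key step: step 11

Remark on numbering: the isoindolin-1-one is numbered C1(=O), N2, C3 (spiro), C3a, C4–C7, C7a; the naphthalene carbons are primed (C1' on C3, C2'–OH, C6'–CH3, C8'–O). The spiro carbon of the target is (S).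

Remark on step 14: the sense of induction of the phosphoric acid cannot be assigned in advance. One calibration run settles the choice of catalyst enantiomer.

Remark on materials: 1, 3, 4, 16 and 22 are taken as purchased.

**Route**

Step 1
Reactants: 1 3-hydroxy-2H-pyran-2-one
Product: 2 3-methoxy-2H-pyran-2-one
Conditions: MeI, K2CO3, acetone, reflux
Reagents that add atoms: iodomethane, CI
Why: Williamson O-methylation of the acidic enol-type hydroxyl, with a carbonate base that does not open the pyrone ring under anhydrous conditions.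

Step 2
Reactants: 3 4-(benzyloxy)benzaldehyde; 4 diethyl succinate
Product: 5 (3E)-4-[4-(benzyloxy)phenyl]-3-(ethoxycarbonyl)but-3-enoic acid
Conditions: t-BuOK, t-BuOH, reflux; then aq HCl
Reagents that add atoms: none
Why: Stobbe condensation, in which aldol addition, lactonization and eliminative ring opening should give the half-ester with the aryl group cis to CH2CO2H (E), the geometry needed for the ring closure of step 3.

Step 3
Reactants: 5 (3E)-4-[4-(benzyloxy)phenyl]-3-(ethoxycarbonyl)but-3-enoic acid
Product: 7 ethyl 4-(acetyloxy)-6-(benzyloxy)naphthalene-2-carboxylate, via naphthol 6 (not isolated)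
Conditions: Ac2O, NaOAc, 140 °C
Reagents that add atoms: acetic anhydride, CC(=O)OC(C)=O
Why: Intramolecular Friedel–Crafts-type acylation by the mixed anhydride on the ortho carbon of the aryl ring, aromatization to naphthol 6 and O-acetylation in the same flask; the two ortho carbons are equivalent, so only one naphthalene can form.

Step 4
Reactants: 7 ethyl 4-(acetyloxy)-6-(benzyloxy)naphthalene-2-carboxylate
Product: 8 ethyl 4-(acetyloxy)-6-(benzyloxy)-5-bromonaphthalene-2-carboxylate
Conditions: NBS, MeCN, 0 °C → rt, dark
Reagents that add atoms: N-bromosuccinimide, O=C1CCC(=O)N1Br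
Why: Electrophilic aromatic bromination at C5, the alpha position ortho to the benzyloxy group and the only strongly activated site, because the other ring carries the ester and the weakly donating acetate and the conjugated position C2 is blocked.

Step 5
Reactants: 8 ethyl 4-(acetyloxy)-6-(benzyloxy)-5-bromonaphthalene-2-carboxylate
Product: 9 7-(benzyloxy)-8-bromo-3-(hydroxymethyl)naphthalen-1-ol
Conditions: iBu2AlH (5 equiv), CH2Cl2, −78 → 0 °C; aq KNaC4H4O6
Reagents that add atoms: none
Why: Hydride reduction of the ethyl ester to the primary alcohol with reductive removal of the aryl acetate, under conditions that leave the aryl bromide and the benzyl ether alone.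

Step 6
Reactants: 9 7-(benzyloxy)-8-bromo-3-(hydroxymethyl)naphthalen-1-ol
Product: 10 [4,6-bis(benzyloxy)-5-bromonaphthalen-2-yl]methanol
Conditions: BnBr, K2CO3, acetone, reflux
Reagents that add atoms: benzyl bromide, BrCc1ccccc1
Why: Williamson etherification in which carbonate deprotonates only the naphthol, so the primary alcohol stays free.

Step 7
Reactants: 10 [4,6-bis(benzyloxy)-5-bromonaphthalen-2-yl]methanol
Product: 12 2,8-bis(benzyloxy)-1-bromo-6-methylnaphthalene, via mesylate 11 (not isolated)
Conditions: Ms2O, Et3N, THF, 0 °C; then LiEt3BH, 0 °C → rt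
Reagents that add atoms: none
Why: Sulfonylation and SN2 displacement of the benzylic mesylate by hydride (deoxygenation of a benzylic alcohol), with a borohydride that does not reduce aryl bromides or benzyl ethers at this temperature.

Step 8
Reactants: 12 2,8-bis(benzyloxy)-1-bromo-6-methylnaphthalene
Product: 15 2,8-bis(benzyloxy)-6-methylnaphthalene-1-carbaldehyde, via aryllithium 13 (not isolated), via lithium hemiaminal alkoxide 14 (not isolated)
Conditions: n-BuLi, THF, −78 °C; then DMF, −78 → 0 °C; then H2O
Reagents that add atoms: N,N-dimethylformamide, CN(C)C=O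
Why: Bromine–lithium exchange, faster than benzylic deprotonation at −78 °C and helped by the two flanking ether oxygens, followed by Bouveault formylation with DMF and hydrolysis of the adduct 14.

Step 9
Reactants: 16 methyl propiolate; 15 2,8-bis(benzyloxy)-6-methylnaphthalene-1-carbaldehyde
Product: 18 methyl 4-[2,8-bis(benzyloxy)-6-methylnaphthalen-1-yl]-4-hydroxybut-2-ynoate (racemic), via lithium acetylide 17 (not isolated)
Conditions: LiN(SiMe3)2, THF, −78 °C; then 15, −78 °C; AcOH quench at −78 °C
Reagents that add atoms: none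
Why: 1,2-Addition of a lithium acetylide to an aldehyde; the acetylide of methyl propiolate is stable at −78 °C and is small and linear enough to reach the carbonyl between the two benzyloxy groups, and the racemic carbinol center is removed in step 10.

Step 10
Reactants: 18 methyl 4-[2,8-bis(benzyloxy)-6-methylnaphthalen-1-yl]-4-hydroxybut-2-ynoate
Product: 19 methyl 4-[2,8-bis(benzyloxy)-6-methylnaphthalen-1-yl]-4-oxobut-2-ynoate
Conditions: MnO2 (activated, excess), CH2Cl2, rt
Reagents that add atoms: none
Why: MnO2 oxidation of a benzylic and propargylic alcohol under neutral conditions, which avoids conjugate addition to the very electrophilic ynone.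

Step 11
Reactants: 2 3-methoxy-2H-pyran-2-one; 19 methyl 4-[2,8-bis(benzyloxy)-6-methylnaphthalen-1-yl]-4-oxobut-2-ynoate
Product: 21 methyl 2-{[2,8-bis(benzyloxy)-6-methylnaphthalen-1-yl]carbonyl}-3-methoxybenzoate, via bicyclic lactone 20 (not isolated)
Conditions: 2 (3 equiv), toluene, 110 °C, sealed tube
Reagents that add atoms: none
Why: 3-Methoxy-2-pyrone adds as an electron-rich 1-oxygenated diene across the doubly activated triple bond in a concerted, asynchronous [4+2] cycloaddition, and the bridged lactone 20 then loses CO2 by retro-[4+2] at the reaction temperature, which makes the sequence irreversible and gives the benzene ring directly. The closest known reaction type is the thermal Diels–Alder reaction of 3-hydroxy- and 3-alkoxy-2-pyrones with acetylenic esters and ketones, which gives substituted benzoates after loss of CO2. Ring A is closed by intermolecular cycloaddition, with C3a–C4 and C7–C7a formed in the same step, so no ring-closure rule for a tethered chain applies. No stereocenter remains, since both bridgehead carbons of 20 become aromatic. The step needs a single orientation: the methoxy group makes C6 of the pyrone the nucleophilic terminus, and C6 should bond first to the alkyne carbon beta to the ketone (the one bearing CO2Me), because the ketone, twisted out of conjugation with the 2,8-disubstituted naphthalene and so fully conjugated with the triple bond, is a stronger acceptor than the ester; the methoxy-bearing pyrone carbon is thereby joined to the aroyl-bearing carbon. The crowded bond between the methoxy-bearing carbon and the aroyl-bearing carbon is the longer, later-forming bond of the transition state, which reduces the steric penalty of this orientation.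

Step 12
Reactants: 21 methyl 2-{[2,8-bis(benzyloxy)-6-methylnaphthalen-1-yl]carbonyl}-3-methoxybenzoate; 22 2-[(tert-butyldimethylsilyl)oxy]ethan-1-amine
Product: 25 3-[2,8-bis(benzyloxy)-6-methylnaphthalen-1-yl]-2-{2-[(tert-butyldimethylsilyl)oxy]ethyl}-3-hydroxy-4-methoxy-2,3-dihydro-1H-isoindol-1-one (racemic), via dimethylaluminium amide 23 (not isolated), via keto amide 24 (not isolated)
Conditions: Me3Al, 22, toluene, 0 °C → rt; then 21, 80 °C; aq KNaC4H4O6
Reagents that add atoms: none
Why: Weinreb-type aminolysis of the methyl ester by the aluminium amide 23 gives the secondary amide 24, whose N–H adds to the neighbouring ketone (ring–chain tautomerism of 2-acylbenzamides, normally on the ring side) to give the hydroxylactam; 21 has no acidic proton to consume the reagent.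

Step 13
Reactants: 25 3-[2,8-bis(benzyloxy)-6-methylnaphthalen-1-yl]-2-{2-[(tert-butyldimethylsilyl)oxy]ethyl}-3-hydroxy-4-methoxy-2,3-dihydro-1H-isoindol-1-one
Product: 26 2-{2-[(tert-butyldimethylsilyl)oxy]ethyl}-3-(2,8-dihydroxy-6-methylnaphthalen-1-yl)-3-hydroxy-4-methoxy-2,3-dihydro-1H-isoindol-1-one (racemic)
Conditions: H2 (1 atm), 10% Pd/C, EtOAc, rt; filtered and used at once
Reagents that add atoms: none
Why: Hydrogenolysis of the two aryl benzyl ethers on Pd/C, which is fast at 1 atm; without acid the tertiary N-acyl hemiaminal should not ionize, so the C3–OH bond, the silyl ether and the lactam are expected to stay intact.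

Step 14
Reactants: 26 2-{2-[(tert-butyldimethylsilyl)oxy]ethyl}-3-(2,8-dihydroxy-6-methylnaphthalen-1-yl)-3-hydroxy-4-methoxy-2,3-dihydro-1H-isoindol-1-one
Product: 28 (1S)-2-{2-[(tert-butyldimethylsilyl)oxy]ethyl}-3'-hydroxy-7-methoxy-7'-methylspiro[isoindoline-1,2'-naphtho[1,8-bc]furan]-3-one, via ortho-quinone methide 27 (not isolated)
Conditions: 3,3'-bis(2,4,6-triisopropylphenyl)-1,1'-binaphthyl-2,2'-diyl hydrogen phosphate (10 mol %, whichever enantiomer leads to the (S)-spiro compound), 4 Å molecular sieves, toluene, −30 °C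
Reagents that add atoms: none
Why: Proposed new method: the phosphoric acid should protonate the C3 hydroxyl of 26 and, helped by the ortho 2'-hydroxyl, expel water to give the ortho-quinone methide 27, which reacts through its twisted, zwitterionic N-acyliminium–naphtholate form (naphthalene plane roughly perpendicular to the C3=N plane) and stays bound to the catalyst through a hydrogen bond from P–OH to its carbonyl oxygen while the phosphoryl oxygen accepts the proton of the peri 8'-hydroxyl; that oxygen then closes the five-membered ring on C3 (5-exo-trig with respect to the C3=N acyliminium form) from the face left open by the 2,4,6-triisopropylphenyl groups, which sets the (S) spiro center, and only the 8'-oxygen can close a ring because the 2'-oxygen would give a four-membered ring and the side-chain oxygen is silylated; the closest known reaction types are chiral-phosphoric-acid-catalyzed additions of oxygen, sulfur and carbon nucleophiles to N-acyl ketiminium ions generated from 3-aryl-3-hydroxyisoindolin-1-ones, additions to ortho-quinone methides generated from ortho-hydroxybenzylic alcohols with the same catalysts, and phosphoric-acid-catalyzed enantioselective spiroketalization, whereas closure of a 2H-naphtho[1,8-bc]furan N,O-ketal by a peri-naphthol has not been shown.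

Step 15
Reactants: 28 (1S)-2-{2-[(tert-butyldimethylsilyl)oxy]ethyl}-3'-hydroxy-7-methoxy-7'-methylspiro[isoindoline-1,2'-naphtho[1,8-bc]furan]-3-one
Product: 29 (1S)-3'-hydroxy-2-(2-hydroxyethyl)-7-methoxy-7'-methylspiro[isoindoline-1,2'-naphtho[1,8-bc]furan]-3-one (CNP0434366.2)
Conditions: HF·pyridine, pyridine, THF, 0 °C
Reagents that add atoms: none
Why: Fluoride cleavage of the primary silyl ether in a pyridine buffer that is neither basic enough to form the 2'-phenoxide nor acidic enough to ionize the N,O-ketal, so the spiro center should not be touched.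

**Compound list**

1 | 3-hydroxy-2H-pyran-2-one | O=c1occcc1O | starting material
2 | 3-methoxy-2H-pyran-2-one | COc1cccoc1=O | intermediate
3 | 4-(benzyloxy)benzaldehyde | O=Cc1ccc(OCc2ccccc2)cc1 | starting material
4 | diethyl succinate | CCOC(=O)CCC(=O)OCC | starting material
5 | (3E)-4-[4-(benzyloxy)phenyl]-3-(ethoxycarbonyl)but-3-enoic acid | CCOC(=O)/C(=C/c1ccc(OCc2ccccc2)cc1)CC(=O)O | intermediate
6 | ethyl 6-(benzyloxy)-4-hydroxynaphthalene-2-carboxylate | CCOC(=O)c1cc(O)c2cc(OCc3ccccc3)ccc2c1 | intermediate (not isolated)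
7 | ethyl 4-(acetyloxy)-6-(benzyloxy)naphthalene-2-carboxylate | CCOC(=O)c1cc(OC(C)=O)c2cc(OCc3ccccc3)ccc2c1 | intermediate
8 | ethyl 4-(acetyloxy)-6-(benzyloxy)-5-bromonaphthalene-2-carboxylate | CCOC(=O)c1cc(OC(C)=O)c2c(Br)c(OCc3ccccc3)ccc2c1 | intermediate
9 | 7-(benzyloxy)-8-bromo-3-(hydroxymethyl)naphthalen-1-ol | OCc1cc(O)c2c(Br)c(OCc3ccccc3)ccc2c1 | intermediate
10 | [4,6-bis(benzyloxy)-5-bromonaphthalen-2-yl]methanol | OCc1cc(OCc2ccccc2)c2c(Br)c(OCc3ccccc3)ccc2c1 | intermediate
11 | [4,6-bis(benzyloxy)-5-bromonaphthalen-2-yl]methyl methanesulfonate | CS(=O)(=O)OCc1cc(OCc2ccccc2)c2c(Br)c(OCc3ccccc3)ccc2c1 | intermediate (not isolated)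
12 | 2,8-bis(benzyloxy)-1-bromo-6-methylnaphthalene | Cc1cc(OCc2ccccc2)c2c(Br)c(OCc3ccccc3)ccc2c1 | intermediate
13 | [2,8-bis(benzyloxy)-6-methylnaphthalen-1-yl]lithium | [Li]c1c(OCc2ccccc2)ccc2cc(C)cc(OCc3ccccc3)c12 | intermediate (not isolated)
14 | lithium [2,8-bis(benzyloxy)-6-methylnaphthalen-1-yl](dimethylamino)methanolate | [Li]OC(N(C)C)c1c(OCc2ccccc2)ccc2cc(C)cc(OCc3ccccc3)c12 | intermediate (not isolated)
15 | 2,8-bis(benzyloxy)-6-methylnaphthalene-1-carbaldehyde | O=Cc1c(OCc2ccccc2)ccc2cc(C)cc(OCc3ccccc3)c12 | intermediate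
16 | methyl propiolate | C#CC(=O)OC | starting material
17 | methyl 3-lithioprop-2-ynoate | [Li]C#CC(=O)OC | intermediate (not isolated)
18 | methyl 4-[2,8-bis(benzyloxy)-6-methylnaphthalen-1-yl]-4-hydroxybut-2-ynoate (racemic) | COC(=O)C#CC(O)c1c(OCc2ccccc2)ccc2cc(C)cc(OCc3ccccc3)c12 | intermediate
19 | methyl 4-[2,8-bis(benzyloxy)-6-methylnaphthalen-1-yl]-4-oxobut-2-ynoate | COC(=O)C#CC(=O)c1c(OCc2ccccc2)ccc2cc(C)cc(OCc3ccccc3)c12 | intermediate
20 | methyl 5-{[2,8-bis(benzyloxy)-6-methylnaphthalen-1-yl]carbonyl}-4-methoxy-3-oxo-2-oxabicyclo[2.2.2]octa-5,7-diene-6-carboxylate (racemic) | COC(=O)C1=C(C(=O)c3c(OCc4ccccc4)ccc4cc(C)cc(OCc5ccccc5)c34)C2(OC)C=CC1OC2=O | intermediate (not isolated)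
21 | methyl 2-{[2,8-bis(benzyloxy)-6-methylnaphthalen-1-yl]carbonyl}-3-methoxybenzoate | COC(=O)c1cccc(OC)c1C(=O)c1c(OCc2ccccc2)ccc2cc(C)cc(OCc3ccccc3)c12 | intermediate
22 | 2-[(tert-butyldimethylsilyl)oxy]ethan-1-amine | NCCO[Si](C)(C)C(C)(C)C | starting material
23 | ({2-[(tert-butyldimethylsilyl)oxy]ethyl}amino)dimethylaluminium | C[Al](C)NCCO[Si](C)(C)C(C)(C)C | intermediate (not isolated)
24 | 2-{[2,8-bis(benzyloxy)-6-methylnaphthalen-1-yl]carbonyl}-N-{2-[(tert-butyldimethylsilyl)oxy]ethyl}-3-methoxybenzamide | COc1cccc(C(=O)NCCO[Si](C)(C)C(C)(C)C)c1C(=O)c1c(OCc2ccccc2)ccc2cc(C)cc(OCc3ccccc3)c12 | intermediate (not isolated)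
25 | 3-[2,8-bis(benzyloxy)-6-methylnaphthalen-1-yl]-2-{2-[(tert-butyldimethylsilyl)oxy]ethyl}-3-hydroxy-4-methoxy-2,3-dihydro-1H-isoindol-1-one (racemic) | COc1cccc2c1C(O)(c1c(OCc3ccccc3)ccc3cc(C)cc(OCc4ccccc4)c13)N(CCO[Si](C)(C)C(C)(C)C)C2=O | intermediate
26 | 2-{2-[(tert-butyldimethylsilyl)oxy]ethyl}-3-(2,8-dihydroxy-6-methylnaphthalen-1-yl)-3-hydroxy-4-methoxy-2,3-dihydro-1H-isoindol-1-one (racemic) | COc1cccc2c1C(O)(c1c(O)ccc3cc(C)cc(O)c13)N(CCO[Si](C)(C)C(C)(C)C)C2=O | intermediate
27 | 2-{2-[(tert-butyldimethylsilyl)oxy]ethyl}-3-(8-hydroxy-6-methyl-2-oxonaphthalen-1(2H)-ylidene)-4-methoxy-2,3-dihydro-1H-isoindol-1-one | COc1cccc2c1C(=C1C(=O)C=Cc3cc(C)cc(O)c13)N(CCO[Si](C)(C)C(C)(C)C)C2=O | intermediate (not isolated)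
28 | (1S)-2-{2-[(tert-butyldimethylsilyl)oxy]ethyl}-3'-hydroxy-7-methoxy-7'-methylspiro[isoindoline-1,2'-naphtho[1,8-bc]furan]-3-one | COc1cccc2c1[C@]1(Oc3cc(C)cc4ccc(O)c1c34)N(CCO[Si](C)(C)C(C)(C)C)C2=O | intermediate
29 | (1S)-3'-hydroxy-2-(2-hydroxyethyl)-7-methoxy-7'-methylspiro[isoindoline-1,2'-naphtho[1,8-bc]furan]-3-one (CNP0434366.2) | COc1cccc2c1[C@]1(Oc3cc(C)cc4ccc(O)c1c34)N(CCO)C2=O | target

**Step count and risks**

Total: 15 steps. Longest linear sequence: 14 steps (steps 2–15, from 3 and 4 to 29); the pyrone branch is one step (step 1).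

Steps most likely to fail:

1. Step 14 (proposed new method). Three processes could spoil it:
   - uncatalyzed or surface-catalyzed ring closure that runs beside the catalyzed one and gives racemic material;
   - reversible ionization of the product N,O-ketal, which would erode the enantiomeric purity with time;
   - slow rotation about the C3–C1' bond in the ion pair, which would move enantioselection into the ionization event.

   Fallback, from 26 back to 28: 26 is closed without a chiral catalyst (diphenyl hydrogen phosphate, CH2Cl2, 4 Å molecular sieves, rt) to the racemic spiro silyl ether 2-{2-[(tert-butyldimethylsilyl)oxy]ethyl}-3'-hydroxy-7-methoxy-7'-methylspiro[isoindoline-1,2'-naphtho[1,8-bc]furan]-3-one (F1). F1 is resolved by preparative chromatography on a polysaccharide chiral stationary phase; the (S)-enantiomer is 28, and the other fraction is the (R)-enantiomer (1R)-2-{2-[(tert-butyldimethylsilyl)oxy]ethyl}-3'-hydroxy-7-methoxy-7'-methylspiro[isoindoline-1,2'-naphtho[1,8-bc]furan]-3-one (F2). F2 can be returned to F1 with the same acid, since the ionization is reversible, and resolved again.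

2. Step 11 (key step). The cycloaddition could proceed in the reverse orientation, with the methoxy-bearing pyrone carbon bonding to the ester-bearing alkyne carbon, or the ynone could decompose thermally before it is consumed.

   Fallback, from 15 back to 25: purchased N,N-diethyl-3-methoxybenzamide is lithiated between its two directing groups (s-BuLi, TMEDA, THF, −78 °C) to [2-(diethylcarbamoyl)-6-methoxyphenyl]lithium (F3). F3 adds to aldehyde 15 to give the carbinol amide 2-{[2,8-bis(benzyloxy)-6-methylnaphthalen-1-yl](hydroxy)methyl}-N,N-diethyl-3-methoxybenzamide (F4). Warming F4 with TsOH in toluene closes the phthalide 3-[2,8-bis(benzyloxy)-6-methylnaphthalen-1-yl]-4-methoxy-2-benzofuran-1(3H)-one (F5), with loss of diethylamine. F5 is opened by Me3Al and amine 22 (through 23) to the hydroxy amide 2-{[2,8-bis(benzyloxy)-6-methylnaphthalen-1-yl](hydroxy)methyl}-N-{2-[(tert-butyldimethylsilyl)oxy]ethyl}-3-methoxybenzamide (F6). Dess–Martin oxidation of the diaryl carbinol of F6 gives keto amide 24, which closes to 25. The bond from ring A to C3 is then made by carbanion addition instead of cycloaddition, and the directed metalation fixes the place of the methoxy group.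

3. Step 13. Once the 2'-hydroxyl is free, the C3–OH bond could be hydrogenolyzed through the quinone methide, or the ring could close early on the catalyst surface to give racemic spiro compound.

   Fallback, from 21 back to 26: the benzyl ethers are removed at the keto ester stage (H2, Pd/C, EtOAc), where no ionizable carbinol is present, to give methyl 2-[(2,8-dihydroxy-6-methylnaphthalen-1-yl)carbonyl]-3-methoxybenzoate (F7). F7 is amidated with an excess of 23 (from Me3Al and 22; two equivalents are taken up by the phenols) at the lowest workable temperature to the keto amide N-{2-[(tert-butyldimethylsilyl)oxy]ethyl}-2-[(2,8-dihydroxy-6-methylnaphthalen-1-yl)carbonyl]-3-methoxybenzamide (F8). F8 closes to 26 by addition of the amide N–H to the neighbouring ketone.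

**Further compounds**

F1 | step 14 | 2-{2-[(tert-butyldimethylsilyl)oxy]ethyl}-3'-hydroxy-7-methoxy-7'-methylspiro[isoindoline-1,2'-naphtho[1,8-bc]furan]-3-one (racemic) | COc1cccc2c1C1(Oc3cc(C)cc4ccc(O)c1c34)N(CCO[Si](C)(C)C(C)(C)C)C2=O
F2 | step 14 | (1R)-2-{2-[(tert-butyldimethylsilyl)oxy]ethyl}-3'-hydroxy-7-methoxy-7'-methylspiro[isoindoline-1,2'-naphtho[1,8-bc]furan]-3-one | COc1cccc2c1[C@@]1(Oc3cc(C)cc4ccc(O)c1c34)N(CCO[Si](C)(C)C(C)(C)C)C2=O
F3 | step 11 | [2-(diethylcarbamoyl)-6-methoxyphenyl]lithium | CCN(CC)C(=O)c1cccc(OC)c1[Li]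
F4 | step 11 | 2-{[2,8-bis(benzyloxy)-6-methylnaphthalen-1-yl](hydroxy)methyl}-N,N-diethyl-3-methoxybenzamide (racemic) | CCN(CC)C(=O)c1cccc(OC)c1C(O)c1c(OCc2ccccc2)ccc2cc(C)cc(OCc3ccccc3)c12
F5 | step 11 | 3-[2,8-bis(benzyloxy)-6-methylnaphthalen-1-yl]-4-methoxy-2-benzofuran-1(3H)-one (racemic) | COc1cccc2c1C(c1c(OCc3ccccc3)ccc3cc(C)cc(OCc4ccccc4)c13)OC2=O
F6 | step 11 | 2-{[2,8-bis(benzyloxy)-6-methylnaphthalen-1-yl](hydroxy)methyl}-N-{2-[(tert-butyldimethylsilyl)oxy]ethyl}-3-methoxybenzamide (racemic) | COc1cccc(C(=O)NCCO[Si](C)(C)C(C)(C)C)c1C(O)c1c(OCc2ccccc2)ccc2cc(C)cc(OCc3ccccc3)c12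
F7 | step 13 | methyl 2-[(2,8-dihydroxy-6-methylnaphthalen-1-yl)carbonyl]-3-methoxybenzoate | COC(=O)c1cccc(OC)c1C(=O)c1c(O)ccc2cc(C)cc(O)c12
F8 | step 13 | N-{2-[(tert-butyldimethylsilyl)oxy]ethyl}-2-[(2,8-dihydroxy-6-methylnaphthalen-1-yl)carbonyl]-3-methoxybenzamide | COc1cccc(C(=O)NCCO[Si](C)(C)C(C)(C)C)c1C(=O)c1c(O)ccc2cc(C)cc(O)c12
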